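**Strategy.** Avarane numbering is used (ring A: C1–C5 and C10; ring B: C5–C10; C11 is the methylene on C4). Everything rests on the C5–C6 bond. The route exploits that C5 lies alpha and C10 beta to C4, whose methylene is a masked ketone. A 2-methylcyclohex-2-enone carrying the intact C9–C8–C7–C6 chain on C10 (both stereocentres set on a lactone template) is turned into its cross-ring dienolate, and C6, as a primary tosylate, alkylates C5. One operation closes ring B and creates the C5 quaternary centre under C9/C8 control. C10 stays sp2 and later takes hydrogen from the alpha face to give the trans ring fusion.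

Key step: step 15

Assumptions: the target is drawn as the free aryl hydrogen sulfate; it would be liberated from its salt on an acidic resin and in practice stored as a salt. Abbreviations in names: Ar = 2-(benzyloxy)-3-{[2-(trimethylsilyl)ethoxy]methoxy}-5-({[tri(propan-2-yl)silyl]oxy}methyl)phenyl; Ar' = the same ring with 2-hydroxy in place of 2-benzyloxy.

**Arylmethyl bromide**

Step 1
Reactants: 1 3-bromo-4,5-dihydroxybenzaldehyde
Product: 2 4-(benzyloxy)-3-bromo-5-hydroxybenzaldehyde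
Conditions: BnBr (1.0 equiv), NaHCO3, NaI (cat.), DMF, 40 °C
Reagents that add atoms: benzyl bromide, BrCc1ccccc1
Why: Williamson etherification of the only phenoxide formed with one equivalent of weak base, the more acidic 4-OH (para to the formyl group, ortho to bromine).

Step 2
Reactants: 2 4-(benzyloxy)-3-bromo-5-hydroxybenzaldehyde
Product: 3 4-(benzyloxy)-3-bromo-5-{[2-(trimethylsilyl)ethoxy]methoxy}benzaldehyde
Conditions: SEMCl, i-Pr2NEt, CH2Cl2, 0 °C to rt
Reagents that add atoms: 2-(trimethylsilyl)ethoxymethyl chloride, C[Si](C)(C)CCOCCl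
Why: alkoxymethylation of the remaining phenol gives a base-stable, fluoride-labile ether orthogonal to the benzyl ether.

Step 3
Reactants: 3 4-(benzyloxy)-3-bromo-5-{[2-(trimethylsilyl)ethoxy]methoxy}benzaldehyde
Product: 4 [4-(benzyloxy)-3-bromo-5-{[2-(trimethylsilyl)ethoxy]methoxy}phenyl]methanol
Conditions: NaBH4, MeOH, 0 °C
Reagents that add atoms: none
Why: borohydride reduction of the aldehyde leaves the aryl bromide and both ethers untouched.

Step 4
Reactants: 4 [4-(benzyloxy)-3-bromo-5-{[2-(trimethylsilyl)ethoxy]methoxy}phenyl]methanol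
Product: 5 {[4-(benzyloxy)-3-bromo-5-{[2-(trimethylsilyl)ethoxy]methoxy}phenyl]methoxy}tri(propan-2-yl)silane
Conditions: TIPSCl, imidazole, DMF, rt
Reagents that add atoms: chlorotri(propan-2-yl)silane, CC(C)[Si](Cl)(C(C)C)C(C)C
Why: silylation of the primary alcohol gives an ether that should survive the later basic steps.

Step 5
Reactants: 5 {[4-(benzyloxy)-3-bromo-5-{[2-(trimethylsilyl)ethoxy]methoxy}phenyl]methoxy}tri(propan-2-yl)silane
Product: 8 Ar-methanol, via aryllithium 6 (not isolated), via aryl aldehyde 7 (not isolated)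
Conditions: n-BuLi, THF, −78 °C; DMF, −78 °C; then MeOH, NaBH4, 0 °C
Reagents that add atoms: N,N-dimethylformamide, CN(C)C=O
Why: bromine–lithium exchange is faster than any deprotonation at −78 °C, and formylation followed by in-flask borohydride reduction installs the one-carbon handle.

Step 6
Reactants: 8 Ar-methanol
Product: 9 Ar-methyl bromide
Conditions: CBr4, PPh3, CH2Cl2, 0 °C
Reagents that add atoms: tetrabromomethane, BrC(Br)(Br)Br
Why: Appel bromination is neutral, so the acid-sensitive SEM and silyl ethers should survive.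

**C1–C5 unit of ring A**

Step 7
Reactants: 10 4-chlorobutanoyl chloride
Product: 11 6-chlorohexan-3-one
Conditions: EtMgBr, Fe(acac)3 (3 mol%), THF, −78 °C
Reagents that add atoms: ethylmagnesium bromide, CC[Mg]Br
Why: iron-catalysed acylation of a Grignard reagent by an acid chloride stops at the ketone and spares the alkyl chloride.

Step 8
Reactants: 11 6-chlorohexan-3-one
Product: 12 2-(3-chloropropyl)-2-ethyl-1,3-dioxolane
Conditions: HOCH2CH2OH, p-TsOH (cat.), toluene, reflux, Dean–Stark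
Reagents that add atoms: ethane-1,2-diol, OCCO
Why: ketalisation masks the ketone so that the chloride can be converted into a Grignard reagent.

**Lactone template and main line**

Step 9
Reactants: 13 methyl hydrogen (R)-3-methylglutarate
Product: 15 (4S)-4-methyloxan-2-one, via hydroxy acid 14 (not isolated)
Conditions: LiBH4 (excess), THF, 0 °C to rt; then 2 M HCl, rt
Reagents that add atoms: none
Why: LiBH4 reduces the ester but not the lithium carboxylate, and acid then lactonises; the stereocentre is untouched (the descriptor changes to S only because the priorities of the two arms swap).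

Step 10
Reactants: 15 (4S)-4-methyloxan-2-one
Product: 17 (4S)-3,4-dimethyloxan-2-one (C3 epimers), via lithium enolate 16 (not isolated)
Conditions: LiN(i-Pr)2, THF, −78 °C; MeI, −78 °C
Reagents that add atoms: iodomethane, CI
Why: lactone enolate methylation; the configuration at C3 is irrelevant because it is erased in the next enolisation.

Step 11
Reactants: 17 (4S)-3,4-dimethyloxan-2-one; 9 Ar-methyl bromide
Product: 19 (3R,4S)-3-(Ar-methyl)-3,4-dimethyloxan-2-one, via lithium enolate 18 (not isolated)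
Conditions: LiN(i-Pr)2, THF, −78 °C; 9, DMPU, −78 to −20 °C
Reagents that add atoms: none
Why: enolate alkylation on the six-membered template occurs anti to the adjacent C4 methyl (pseudoaxial to avoid allylic strain), placing the arylmethyl group trans and the C3 methyl cis to it, which sets the future C9 relative to C8.

Step 12
Reactants: 19 (3R,4S)-3-(Ar-methyl)-3,4-dimethyloxan-2-one; 12 2-(3-chloropropyl)-2-ethyl-1,3-dioxolane
Product: 21 (5R,6S)-5-(Ar-methyl)-1-(2-ethyl-1,3-dioxolan-2-yl)-8-hydroxy-5,6-dimethyloctan-4-one (in equilibrium with its cyclic hemiketal), via Grignard reagent 20 (not isolated)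
Conditions: 12, Mg, THF, reflux; then 19, THF, −78 to 0 °C; aq. NH4Cl
Reagents that add atoms: none
Why: Grignard addition to the lactone should stop after one addition because the magnesium lactolate persists until work-up and the released ketone is flanked by the quaternary centre.

Step 13
Reactants: 21 (5R,6S)-5-(Ar-methyl)-1-(2-ethyl-1,3-dioxolan-2-yl)-8-hydroxy-5,6-dimethyloctan-4-one
Product: 23 3-[(2R,3S)-1-Ar-5-hydroxy-2,3-dimethylpentan-2-yl]-2-methylcyclohex-2-en-1-one, via diketone 22 (not isolated)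
Conditions: PPTS, acetone/H2O, 60 °C; then KOH, MeOH, 65 °C
Reagents that add atoms: water, O
Why: ketal hydrolysis followed by intramolecular aldol condensation (Robinson-type closure of ring A); only attack of C5 on the C10 carbonyl gives a six-membered ring, and dehydration makes it irreversible.

Step 14
Reactants: 23 3-[(2R,3S)-1-Ar-5-hydroxy-2,3-dimethylpentan-2-yl]-2-methylcyclohex-2-en-1-one
Product: 24 (3S,4R)-5-Ar-3,4-dimethyl-4-(2-methyl-3-oxocyclohex-1-en-1-yl)pentyl 4-methylbenzenesulfonate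
Conditions: TsCl, pyridine, DMAP (cat.), CH2Cl2, 0 °C
Reagents that add atoms: 4-methylbenzenesulfonyl chloride, Cc1ccc(S(=O)(=O)Cl)cc1
Why: sulfonylation turns the primary C6 alcohol into the leaving group for ring closure.

Step 15
Reactants: 24 (3S,4R)-5-Ar-3,4-dimethyl-4-(2-methyl-3-oxocyclohex-1-en-1-yl)pentyl 4-methylbenzenesulfonate
Product: 26 (5R,6S,8aS)-5-(Ar-methyl)-5,6,8a-trimethyl-3,5,6,7,8,8a-hexahydronaphthalen-1(2H)-one, via potassium dienolate 25 (not isolated)
Conditions: KOt-Bu (1.2 equiv), t-BuOH/THF, 0 °C to rt, high dilution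
Reagents that add atoms: none
Why: KOt-Bu equilibrates enone 24 to the cross-ring dienolate 25 (deprotonation at C1), whose alpha-carbon C5 displaces the C6 tosylate in an intramolecular SN2 reaction, the ring-closing counterpart of the deconjugative alpha-alkylation of extended enolates used for gem-dialkylation of bicyclic enones. Ring B closes in the 6-(enolexo)-exo-tet mode through a chair. The new C5 stereocentre is controlled by C8 and C9: ring A holds C4 in the dienolate plane, so the C5 methyl must take the axial site of the forming ring, syn to the axial C9 substituent, and with the C8 methyl equatorial that substituent is the C9 methyl and not the arylmethyl group, which gives 5S. The step needs C5 over C1 and over oxygen: the alpha-carbon carries the larger coefficient and lies next to the metal-bound oxygen, O-alkylation would need an eight-membered ring, and high dilution suppresses intermolecular reaction. C10 is deliberately kept trigonal, because closure onto C5 from a saturated C10 would enforce a cis ring fusion.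

Step 16
Reactants: 26 (5R,6S,8aS)-5-(Ar-methyl)-5,6,8a-trimethyl-3,5,6,7,8,8a-hexahydronaphthalen-1(2H)-one
Product: 27 (4aS,5R,6S,8aS)-5-(Ar-methyl)-5,6,8a-trimethyloctahydronaphthalen-1(2H)-one
Conditions: Mn(dpm)3 (10 mol%), PhSiH3, t-BuOOH, i-PrOH, rt
Reagents that add atoms: none
Why: radical (MHAT) hydrogenation of the hindered trisubstituted alkene; the tertiary C10 radical should take hydrogen from the alpha face because the beta face is covered by the two syn-axial methyls on C5 and C9, giving the thermodynamically preferred trans fusion (10S).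

Step 17
Reactants: 27 (4aS,5R,6S,8aS)-5-(Ar-methyl)-5,6,8a-trimethyloctahydronaphthalen-1(2H)-one
Product: 28 (4aS,5R,6S,8aS)-5-(Ar'-methyl)-5,6,8a-trimethyloctahydronaphthalen-1(2H)-one
Conditions: H2 (1 atm), 10% Pd/C, EtOAc, rt
Reagents that add atoms: none
Why: hydrogenolysis of the aryl benzyl ether frees only the phenol that is to be sulfated, at a stage where no alkene is present.

Step 18
Reactants: 28 (4aS,5R,6S,8aS)-5-(Ar'-methyl)-5,6,8a-trimethyloctahydronaphthalen-1(2H)-one
Product: 29 2-{[(1R,2S,4aS,8aS)-1,2,4a-trimethyl-5-methylidenedecahydronaphthalen-1-yl]methyl}-6-{[2-(trimethylsilyl)ethoxy]methoxy}-4-({[tri(propan-2-yl)silyl]oxy}methyl)phenol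
Conditions: Ph3PCH3Br, KOt-Bu (excess), toluene, 90 °C
Reagents that add atoms: methyltriphenylphosphonium bromide, C[P+](c1ccccc1)(c1ccccc1)c1ccccc1.[Br-]
Why: Wittig methylenation of the hindered C4 ketone under forcing salt-free-type conditions; the first equivalent of ylide is spent on the phenol, and the quaternary C5 cannot epimerise.

Step 19
Reactants: 29 the methylidene phenol of step 18
Product: 30 pyridinium 2-{[(1R,2S,4aS,8aS)-1,2,4a-trimethyl-5-methylidenedecahydronaphthalen-1-yl]methyl}-6-{[2-(trimethylsilyl)ethoxy]methoxy}-4-({[tri(propan-2-yl)silyl]oxy}methyl)phenyl sulfate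
Conditions: SO3·pyridine, pyridine, 50 °C
Reagents that add atoms: sulfur trioxide–pyridine complex, O=S(=O)([O-])[n+]1ccccc1
Why: O-sulfonation of the only free hydroxyl group; the complex is mild enough to leave the exocyclic alkene alone.

Step 20
Reactants: 30 the pyridinium aryl sulfate of step 19
Product: 31 2-hydroxy-4-(hydroxymethyl)-6-{[(1R,2S,4aS,8aS)-1,2,4a-trimethyl-5-methylidenedecahydronaphthalen-1-yl]methyl}phenyl hydrogen sulfate (CNP0353860.3)
Conditions: Bu4NF (excess), THF, 50 °C; then Dowex 50W (H+ form), MeOH/H2O, 0 °C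
Reagents that add atoms: none
Why: fluoride removes the silyl ether and, by fragmentation, the SEM ether, while the aryl sulfate monoester is stable to fluoride and base and the alkene never meets strong acid.

**Compound list**

1 | 3-bromo-4,5-dihydroxybenzaldehyde | O=Cc1cc(O)c(O)c(Br)c1 | starting material
2 | 4-(benzyloxy)-3-bromo-5-hydroxybenzaldehyde | O=Cc1cc(O)c(OCc2ccccc2)c(Br)c1 | intermediate
3 | 4-(benzyloxy)-3-bromo-5-{[2-(trimethylsilyl)ethoxy]methoxy}benzaldehyde | O=Cc1cc(OCOCC[Si](C)(C)C)c(OCc2ccccc2)c(Br)c1 | intermediate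
4 | [4-(benzyloxy)-3-bromo-5-{[2-(trimethylsilyl)ethoxy]methoxy}phenyl]methanol | OCc1cc(OCOCC[Si](C)(C)C)c(OCc2ccccc2)c(Br)c1 | intermediate
5 | {[4-(benzyloxy)-3-bromo-5-{[2-(trimethylsilyl)ethoxy]methoxy}phenyl]methoxy}tri(propan-2-yl)silane | CC(C)[Si](OCc1cc(OCOCC[Si](C)(C)C)c(OCc2ccccc2)c(Br)c1)(C(C)C)C(C)C | intermediate
6 | Ar-lithium (aryllithium from 5) | CC(C)[Si](OCc1cc(OCOCC[Si](C)(C)C)c(OCc2ccccc2)c([Li])c1)(C(C)C)C(C)C | intermediate
7 | Ar-carbaldehyde: 2-(benzyloxy)-3-{[2-(trimethylsilyl)ethoxy]methoxy}-5-({[tri(propan-2-yl)silyl]oxy}methyl)benzaldehyde | CC(C)[Si](OCc1cc(OCOCC[Si](C)(C)C)c(OCc2ccccc2)c(C=O)c1)(C(C)C)C(C)C | intermediate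
8 | Ar-methanol | CC(C)[Si](OCc1cc(OCOCC[Si](C)(C)C)c(OCc2ccccc2)c(CO)c1)(C(C)C)C(C)C | intermediate
9 | Ar-methyl bromide | CC(C)[Si](OCc1cc(OCOCC[Si](C)(C)C)c(OCc2ccccc2)c(CBr)c1)(C(C)C)C(C)C | intermediate
10 | 4-chlorobutanoyl chloride | O=C(Cl)CCCCl | starting material
11 | 6-chlorohexan-3-one | CCC(=O)CCCCl | intermediate
12 | 2-(3-chloropropyl)-2-ethyl-1,3-dioxolane | CCC1(CCCCl)OCCO1 | intermediate
13 | methyl hydrogen (R)-3-methylglutarate, (3R)-5-methoxy-3-methyl-5-oxopentanoic acid | COC(=O)C[C@H](C)CC(=O)O | starting material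
14 | (3S)-5-hydroxy-3-methylpentanoic acid | OCC[C@H](C)CC(=O)O | intermediate
15 | (4S)-4-methyloxan-2-one | O=C1C[C@@H](C)CCO1 | intermediate
16 | lithium enolate of 15 | [Li]OC1=C[C@@H](C)CCO1 | intermediate
17 | (4S)-3,4-dimethyloxan-2-one (C3 epimers, 3,4-trans expected to dominate) | O=C1C(C)[C@@H](C)CCO1 | intermediate
18 | lithium enolate of 17 | [Li]OC1=C(C)[C@@H](C)CCO1 | intermediate
19 | (3R,4S)-3-(Ar-methyl)-3,4-dimethyloxan-2-one | O=C1[C@](C)(Cc2cc(CO[Si](C(C)C)(C(C)C)C(C)C)cc(OCOCC[Si](C)(C)C)c2OCc3ccccc3)[C@@H](C)CCO1 | intermediate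
20 | [3-(2-ethyl-1,3-dioxolan-2-yl)propyl]magnesium chloride | CCC1(CCC[Mg]Cl)OCCO1 | intermediate
21 | (5R,6S)-5-(Ar-methyl)-1-(2-ethyl-1,3-dioxolan-2-yl)-8-hydroxy-5,6-dimethyloctan-4-one (drawn open-chain) | CCC1(CCCC(=O)[C@](C)(Cc2cc(CO[Si](C(C)C)(C(C)C)C(C)C)cc(OCOCC[Si](C)(C)C)c2OCc3ccccc3)[C@@H](C)CCO)OCCO1 | intermediate
22 | (8R,9S)-8-(Ar-methyl)-11-hydroxy-8,9-dimethylundecane-3,7-dione | CCC(=O)CCCC(=O)[C@](C)(Cc2cc(CO[Si](C(C)C)(C(C)C)C(C)C)cc(OCOCC[Si](C)(C)C)c2OCc3ccccc3)[C@@H](C)CCO | intermediate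
23 | 3-[(2R,3S)-1-Ar-5-hydroxy-2,3-dimethylpentan-2-yl]-2-methylcyclohex-2-en-1-one | CC1=C(CCCC1=O)[C@](C)(Cc2cc(CO[Si](C(C)C)(C(C)C)C(C)C)cc(OCOCC[Si](C)(C)C)c2OCc3ccccc3)[C@@H](C)CCO | intermediate
24 | (3S,4R)-5-Ar-3,4-dimethyl-4-(2-methyl-3-oxocyclohex-1-en-1-yl)pentyl 4-methylbenzenesulfonate | CC1=C(CCCC1=O)[C@](C)(Cc2cc(CO[Si](C(C)C)(C(C)C)C(C)C)cc(OCOCC[Si](C)(C)C)c2OCc3ccccc3)[C@@H](C)CCOS(=O)(=O)c4ccc(C)cc4 | intermediate
25 | potassium cross-ring dienolate of 24 (O–C4=C5–C10=C1) | [K]OC1=C(C)C(=CCC1)[C@](C)(Cc2cc(CO[Si](C(C)C)(C(C)C)C(C)C)cc(OCOCC[Si](C)(C)C)c2OCc3ccccc3)[C@@H](C)CCOS(=O)(=O)c4ccc(C)cc4 | intermediate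
26 | (5R,6S,8aS)-5-(Ar-methyl)-5,6,8a-trimethyl-3,5,6,7,8,8a-hexahydronaphthalen-1(2H)-one | O=C1CCC=C2[C@](C)(Cc3cc(CO[Si](C(C)C)(C(C)C)C(C)C)cc(OCOCC[Si](C)(C)C)c3OCc4ccccc4)[C@@H](C)CC[C@]12C | intermediate
27 | (4aS,5R,6S,8aS)-5-(Ar-methyl)-5,6,8a-trimethyloctahydronaphthalen-1(2H)-one | O=C1CCC[C@H]2[C@](C)(Cc3cc(CO[Si](C(C)C)(C(C)C)C(C)C)cc(OCOCC[Si](C)(C)C)c3OCc4ccccc4)[C@@H](C)CC[C@]12C | intermediate
28 | (4aS,5R,6S,8aS)-5-(Ar'-methyl)-5,6,8a-trimethyloctahydronaphthalen-1(2H)-one | O=C1CCC[C@H]2[C@](C)(Cc3cc(CO[Si](C(C)C)(C(C)C)C(C)C)cc(OCOCC[Si](C)(C)C)c3O)[C@@H](C)CC[C@]12C | intermediate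
29 | 2-{[(1R,2S,4aS,8aS)-1,2,4a-trimethyl-5-methylidenedecahydronaphthalen-1-yl]methyl}-6-{[2-(trimethylsilyl)ethoxy]methoxy}-4-({[tri(propan-2-yl)silyl]oxy}methyl)phenol | C=C1CCC[C@H]2[C@](C)(Cc3cc(CO[Si](C(C)C)(C(C)C)C(C)C)cc(OCOCC[Si](C)(C)C)c3O)[C@@H](C)CC[C@]12C | intermediate
30 | pyridinium salt of the aryl sulfate of 29 | C=C1CCC[C@H]2[C@](C)(Cc3cc(CO[Si](C(C)C)(C(C)C)C(C)C)cc(OCOCC[Si](C)(C)C)c3OS(=O)(=O)[O-])[C@@H](C)CC[C@]12C.c1cc[nH+]cc1 | intermediate
31 | 2-hydroxy-4-(hydroxymethyl)-6-{[(1R,2S,4aS,8aS)-1,2,4a-trimethyl-5-methylidenedecahydronaphthalen-1-yl]methyl}phenyl hydrogen sulfate | C=C1CCC[C@H]2[C@](C)(Cc3cc(CO)cc(O)c3OS(=O)(=O)O)[C@@H](C)CC[C@]12C | target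

**Step count.** Total: 20 steps. Longest linear sequence: 16 steps (steps 1–6, then 11–20).

**Steps most likely to fail**

1. Step 15 (key step). The ambident dienolate may be alkylated at the gamma-carbon C1, which also gives a six-membered ring and avoids the developing 1,3-diaxial methyl/methyl contact, or the base may eliminate the tosylate. Fallback, setting out from 24 and coming back at 26: chloride exchange (LiCl, DMF, 60 °C) would give 3-[(2R,3S)-1-Ar-5-chloro-2,3-dimethylpentan-2-yl]-2-methylcyclohex-2-en-1-one F1. Condensation with cyclohexylamine (TiCl4, Et3N, toluene) would give its N-cyclohexyl imine F2. Deprotonation with LiN(i-Pr)2 (THF, −78 to 0 °C) would generate the metalloenamine, a class of nucleophile that alkylates at the alpha-carbon, and ring closure would give the N-cyclohexyl imine of the bicyclic ketone F3. Buffered hydrolysis (NaOAc, AcOH, H2O) should return 26.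

2. Step 13. The aldol addition of C5 onto the neopentyl-type C10 ketone is reversible and may stall before dehydration, or the C6 hydroxyl may hold the ketone as a hemiketal. Fallback, setting out from 19 and coming back at 23, replacing the reversible aldol by an irreversible olefination: aminolysis of the lactone with MeNH(OMe)·HCl and Me3Al would give (2R,3S)-2-(Ar-methyl)-5-hydroxy-N-methoxy-N,2,3-trimethylpentanamide F4. Vinylmagnesium bromide (excess, THF, 0 °C) would give (4R,5S)-4-(Ar-methyl)-7-hydroxy-4,5-dimethylhept-1-en-3-one F5. The dianion of diethyl (3-oxobutan-2-yl)phosphonate (NaH, then n-BuLi) would add through its terminal carbon to the enone to give diethyl [(8R,9S)-8-(Ar-methyl)-11-hydroxy-8,9-dimethyl-3,7-dioxoundecan-2-yl]phosphonate F6. Its phosphonate anion should close ring A on warming by intramolecular Horner–Wadsworth–Emmons reaction to give 23.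

3. Step 11. Alkylation of the fully substituted lactone enolate with the hindered, electron-rich benzylic bromide may be slow, with loss of the bromide, O-alkylation or eroded facial selectivity. Fallback, setting out from 17 and coming back at 19, with aldehyde 7 isolated from step 5 by aqueous work-up before the borohydride is added: aldol addition of enolate 18 to 7 (−78 °C, same anti approach) would give (3S,4S)-3-[Ar(hydroxy)methyl]-3,4-dimethyloxan-2-one F7 as carbinol epimers. 1,1'-Thiocarbonyldiimidazole with DMAP would give O-{Ar[(3S,4S)-3,4-dimethyl-2-oxooxan-3-yl]methyl} 1H-imidazole-1-carbothioate F8. Barton–McCombie deoxygenation (Bu3SnH, AIBN, toluene, 90 °C) should give 19.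

Further compounds
F1 | step 15 | 3-[(2R,3S)-1-Ar-5-chloro-2,3-dimethylpentan-2-yl]-2-methylcyclohex-2-en-1-one | CC1=C(CCCC1=O)[C@](C)(Cc2cc(CO[Si](C(C)C)(C(C)C)C(C)C)cc(OCOCC[Si](C)(C)C)c2OCc3ccccc3)[C@@H](C)CCCl
F2 | step 15 | N-cyclohexyl imine of F1 | CC1=C(CCCC1=NC4CCCCC4)[C@](C)(Cc2cc(CO[Si](C(C)C)(C(C)C)C(C)C)cc(OCOCC[Si](C)(C)C)c2OCc3ccccc3)[C@@H](C)CCCl
F3 | step 15 | N-cyclohexyl imine of 26 | N(C5CCCCC5)=C1CCC=C2[C@](C)(Cc3cc(CO[Si](C(C)C)(C(C)C)C(C)C)cc(OCOCC[Si](C)(C)C)c3OCc4ccccc4)[C@@H](C)CC[C@]12C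
F4 | step 13 | (2R,3S)-2-(Ar-methyl)-5-hydroxy-N-methoxy-N,2,3-trimethylpentanamide | CON(C)C(=O)[C@](C)(Cc2cc(CO[Si](C(C)C)(C(C)C)C(C)C)cc(OCOCC[Si](C)(C)C)c2OCc3ccccc3)[C@@H](C)CCO
F5 | step 13 | (4R,5S)-4-(Ar-methyl)-7-hydroxy-4,5-dimethylhept-1-en-3-one | C=CC(=O)[C@](C)(Cc2cc(CO[Si](C(C)C)(C(C)C)C(C)C)cc(OCOCC[Si](C)(C)C)c2OCc3ccccc3)[C@@H](C)CCO
F6 | step 13 | diethyl [(8R,9S)-8-(Ar-methyl)-11-hydroxy-8,9-dimethyl-3,7-dioxoundecan-2-yl]phosphonate | CCOP(=O)(OCC)C(C)C(=O)CCCC(=O)[C@](C)(Cc2cc(CO[Si](C(C)C)(C(C)C)C(C)C)cc(OCOCC[Si](C)(C)C)c2OCc3ccccc3)[C@@H](C)CCO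
F7 | step 11 | (3S,4S)-3-[Ar(hydroxy)methyl]-3,4-dimethyloxan-2-one | O=C1[C@](C)(C(O)c2cc(CO[Si](C(C)C)(C(C)C)C(C)C)cc(OCOCC[Si](C)(C)C)c2OCc3ccccc3)[C@@H](C)CCO1
F8 | step 11 | O-{Ar[(3S,4S)-3,4-dimethyl-2-oxooxan-3-yl]methyl} 1H-imidazole-1-carbothioate | O=C1[C@](C)(C(OC(=S)n4ccnc4)c2cc(CO[Si](C(C)C)(C(C)C)C(C)C)cc(OCOCC[Si](C)(C)C)c2OCc3ccccc3)[C@@H](C)CCO1
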